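**Strategy.** Everything rests on reading ring A as a Diels–Alder adduct. The C2 ketone and C3 oxygen, flanked by C1H2 and the gem-dimethyl C4, are the retron of a 2,3-bis(silyloxy)diene C1=C2–C3=C4. The ring-fusion bond C5–C10 of ring B is the alkene of a β-methylcyclohexenone activated by a temporary C6 carbonyl. One Lewis-acid cycloaddition joins C1–C10 and C4–C5, builds the quaternary C10 under control of a sacrificial C8 methyl stereocentre and delivers ring A as a masked acyloin. The precursors are a bis-silyl enol ether of 4-methylpentane-2,3-dione and an enantioenriched Hagemann-type keto ester; C5, C9 and C3 are set afterwards by equilibration or kinetic protonation.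

Key step: step 3

Remark: drimane numbering is used for the decalin (ring A = C1–C5, C10; ring B = C5–C10; C11 on C9; methyls on C4, C4, C8, C10). "Methyl face" means the face that carries the C10 methyl, which sits as in the target in every bicyclic compound. TBS = tert-butyldimethylsilyl.

Step 1
Reactants: 1 4-methylpentane-2,3-dione
Product: 2 4-methyl-2,3-bis(tert-butyldimethylsilyloxy)penta-1,3-diene
Conditions: TBSOTf (2.3 equiv), Et3N, CH2Cl2, 0 °C to rt
Reagents that add atoms: tert-butyldimethylsilyl triflate, CC(C)(C)[Si](C)(C)OS(=O)(=O)C(F)(F)F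
Why: Soft enolisation of both carbonyl groups of the 1,2-diketone (double silyl enol ether formation, as known for biacetyl) can give only this cross-conjugated diene, because each ketone has a single enolisable side.

Step 2
Reactants: 3 ethyl acetoacetate; 4 (E)-pent-3-en-2-one
Product: 6 ethyl (1S,6R)-2,6-dimethyl-4-oxocyclohex-2-ene-1-carboxylate, via Michael adduct 5 (not isolated)
Conditions: 9-amino-9-deoxy-epi-quinine (20 mol %), PhCO2H, toluene, rt; then p-TsOH, toluene, reflux (Dean–Stark)
Reagents that add atoms: none
Why: Iminium-activated asymmetric Michael addition of the β-keto ester sets the methyl-bearing centre (the quinine- or quinidine-derived amine is chosen for the 6R series), and acid-mediated aldol condensation of the methyl ketone onto the acetoacetate carbonyl (organocatalytic Robinson annulation) closes the Hagemann-type enone, whose epimerisable C1 centre is of no consequence later.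

Step 3
Reactants: 2 4-methyl-2,3-bis(tert-butyldimethylsilyloxy)penta-1,3-diene; 6 ethyl (1S,6R)-2,6-dimethyl-4-oxocyclohex-2-ene-1-carboxylate
Product: 7 cis-fused adduct, ethyl 2,3-bis(TBS-oxy)-6-oxodrim-2-en-11-oate with H-5, the C8 methyl and the C10 methyl on one face and the C9 ester on the other
Conditions: AlBr3/AlMe3 (10:1, 30 mol %), toluene/CH2Cl2, −5 °C to rt
Reagents that add atoms: none
Why: The aluminium Lewis acid binds the C6 carbonyl of 6; the unsubstituted diene terminus C1 (nucleophilic carbon of the C2 silyl enol ether) bonds to the β-carbon C10 and the gem-dimethyl terminus C4 to C5 in a strongly asynchronous Diels–Alder reaction that may be stepwise (Mukaiyama–Michael addition, then closure of the aluminium enolate onto the silyloxyallyl cation). The closest known reaction type is the mixed AlBr3/AlMe3-catalysed Diels–Alder reaction of hindered 2-silyloxydienes bearing a gem-dimethyl terminus with β-substituted cyclohexenones. Ring A closes as a six-membered ring by intermolecular [4+2] cycloaddition, suprafacial on both partners, so ring B stays intact and becomes cis-fused (in the stepwise limit the second bond forms by 6-endo-trig Michael closure). C10 is controlled by the C8 methyl of 6: the diene adds to the enone face opposite to this methyl (axial attack on the half-chair with the methyl equatorial, as usual for 5-substituted cyclohexenones), and C5 follows as cis and is corrected in step 5. The step needs regioselectivity, secured by the unhindered nucleophilic C1 meeting the β-carbon, and π-facial selectivity, secured by the C8 methyl; endo/exo selectivity is irrelevant because the diene termini create no stereocentre.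

Step 4
Reactants: 7 cis-fused adduct
Product: 8 cis-fused enone, ethyl 2,3-bis(TBS-oxy)-6-oxodrima-2,7-dien-11-oate (H-5 on the methyl face, C9 ester on the opposite face)
Conditions: LiN(i-Pr)2, THF, −78 °C; then PhS(Cl)=N-t-Bu, −78 °C
Reagents that add atoms: none
Why: Kinetic deprotonation at the unhindered C7 methylene and reaction of the enolate with the sulfinimidoyl chloride gives the enone by syn elimination (Mukaiyama dehydrogenation), which removes the relay stereocentre C8 once it has done its work.

Step 5
Reactants: 8 cis-fused enone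
Product: 9 trans-fused enone, ethyl 2,3-bis(TBS-oxy)-6-oxodrima-2,7-dien-11-oate (H-5 opposite to the methyl face)
Conditions: t-BuOK (0.2 equiv), t-BuOH/THF, rt
Reagents that add atoms: none
Why: Equilibration through the C6 enolate should convert the cis ring fusion into the trans-decalin (thermodynamic epimerisation at C5), feasible now that C8 is trigonal and no 1,3-diaxial methyl pair arises; the alkene should stay conjugated with the ketone as in Hagemann's ester, and the C9 configuration is immaterial because C9 becomes trigonal in step 6.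

Step 6
Reactants: 9 trans-fused enone
Product: 10 ethyl 2,3-bis(TBS-oxy)-6-(trifluoromethylsulfonyloxy)drima-2,6,8-trien-11-oate
Conditions: NaH, cat. t-BuOH, THF, 0 °C to rt; then PhNTf2, 0 °C
Reagents that add atoms: N-phenylbis(trifluoromethanesulfonimide), O=S(=O)(N(c1ccccc1)S(=O)(=O)C(F)(F)F)C(F)(F)F
Why: The vinylogous β-keto ester is deprotonated at C9 under equilibrating conditions and the extended enolate is sulfonylated on the ketone oxygen (enol triflate formation), which turns the C6 oxygen into a leaving group without touching C5.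

Step 7
Reactants: 10 dienyl triflate
Product: 11 ethyl 2,3-bis(TBS-oxy)drima-2,6,8-trien-11-oate
Conditions: Pd(OAc)2 (5 mol %), PPh3, HCO2H, n-Bu3N, DMF, 60 °C
Reagents that add atoms: none
Why: Palladium-catalysed formate reduction of the enol triflate (oxidative addition, formate-to-hydride exchange, reductive elimination) replaces the C6 oxygen by hydrogen and leaves the conjugated 6,8-dienoate.

Step 8
Reactants: 11 dienoate
Product: 12 ethyl 2,3-bis(TBS-oxy)drima-2,7-dien-11-oate with the C9 ester on the methyl face (H-5 and H-9 opposite)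
Conditions: Li, NH3/THF, t-BuOH (1 equiv), −78 °C; then NH4Cl
Reagents that add atoms: none
Why: Dissolving-metal reduction of the conjugated dienoate (Birch-type 1,6-reduction) adds hydrogen at C6 and leaves the ester dienolate, whose kinetic protonation at C9 from the face opposite to the axial C10 methyl gives the β,γ-unsaturated ester with the C7=C8 alkene and the C9 ester cis to the angular methyl.

Step 9
Reactants: 12 β,γ-unsaturated ester
Product: 13 2,3-bis(TBS-oxy)drima-2,7-dien-11-ol
Conditions: i-Bu2AlH, CH2Cl2, −78 to 0 °C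
Reagents that add atoms: none
Why: Hydride reduction of the ester to the primary alcohol affects neither the silyl enol ethers nor the stereocentres.

Step 10
Reactants: 13 primary alcohol; 14 umbelliferone (7-hydroxycoumarin)
Product: 15 7-{[2,3-bis(TBS-oxy)drima-2,7-dien-11-yl]oxy}coumarin
Conditions: PPh3, DIAD, THF, 0 °C to rt
Reagents that add atoms: none
Why: Mitsunobu etherification of the primary C11 alcohol with the acidic phenol forms the aryl ether at a non-stereogenic carbon.

Step 11
Reactants: 15 bis-silyl enediol ether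
Product: 17 7-{[(3S,5S,9R,10R)-3-hydroxy-2-oxodrim-7-en-11-yl]oxy}coumarin, via silyloxy ketone 16 (not isolated)
Conditions: n-Bu4NF/AcOH, THF, −20 °C; then aq. HF, MeCN, rt
Reagents that add atoms: none
Why: Fluoride should attack the less hindered silicon on O2 (O3 is flanked by the C4 gem-dimethyl group), the buffered enolate is protonated at C3 on the face opposite to the angular methyl and the axial C4 methyl so that O3 ends equatorial and cis to the C10 methyl, and aqueous HF then cleaves the remaining silyl ether (selective desilylation with kinetic protonation).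

Step 12
Reactants: 17 α-hydroxy ketone; 18 angelic acid
Product: 20 7-{[(3S,5S,9R,10R)-3-angeloyloxy-2-oxodrim-7-en-11-yl]oxy}coumarin (CNP0111364.1), via mixed anhydride 19 (not isolated)
Conditions: 18, 2,4,6-Cl3C6H2COCl, Et3N, toluene, rt; then 17, 75 °C
Reagents that add atoms: none
Why: Acylation with the mixed anhydride of angelic and 2,4,6-trichlorobenzoic acid without a nucleophilic catalyst (Yamaguchi-type esterification) is the established way to make an angelate without isomerisation to the tiglate, and the alcohol attacks the less hindered angeloyl carbonyl.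

**Compound list**
1 | 4-methylpentane-2,3-dione | CC(=O)C(=O)C(C)C | starting material
2 | 4-methyl-2,3-bis(tert-butyldimethylsilyloxy)penta-1,3-diene | C=C(O[Si](C)(C)C(C)(C)C)C(O[Si](C)(C)C(C)(C)C)=C(C)C | intermediate
3 | ethyl acetoacetate | CCOC(=O)CC(C)=O | starting material
4 | (E)-pent-3-en-2-one | C/C=C/C(C)=O | starting material
5 | ethyl (3R)-2-acetyl-3-methyl-5-oxohexanoate (C2 epimers) | CCOC(=O)C(C(C)=O)[C@H](C)CC(C)=O | intermediate
6 | ethyl (1S,6R)-2,6-dimethyl-4-oxocyclohex-2-ene-1-carboxylate | CCOC(=O)[C@@H]1C(C)=CC(=O)C[C@H]1C | intermediate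
7 | cis-fused ethyl 2,3-bis(TBS-oxy)-6-oxodrim-2-en-11-oate (H-5, 8-methyl, 10-methyl syn; 9-ester anti) | CC(C)(C)[Si](C)(C)OC1=C(O[Si](C)(C)C(C)(C)C)C[C@@]2(C)[C@@H](C(=O)OCC)[C@H](C)CC(=O)[C@H]2C1(C)C | intermediate
8 | cis-fused ethyl 2,3-bis(TBS-oxy)-6-oxodrima-2,7-dien-11-oate | CC(C)(C)[Si](C)(C)OC1=C(O[Si](C)(C)C(C)(C)C)C[C@@]2(C)[C@@H](C(=O)OCC)C(C)=CC(=O)[C@H]2C1(C)C | intermediate
9 | trans-fused ethyl 2,3-bis(TBS-oxy)-6-oxodrima-2,7-dien-11-oate | CC(C)(C)[Si](C)(C)OC1=C(O[Si](C)(C)C(C)(C)C)C[C@@]2(C)[C@@H](C(=O)OCC)C(C)=CC(=O)[C@@H]2C1(C)C | intermediate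
10 | ethyl 2,3-bis(TBS-oxy)-6-(trifluoromethylsulfonyloxy)drima-2,6,8-trien-11-oate | CC(C)(C)[Si](C)(C)OC1=C(O[Si](C)(C)C(C)(C)C)C[C@@]2(C)C(C(=O)OCC)=C(C)C=C(OS(=O)(=O)C(F)(F)F)[C@@H]2C1(C)C | intermediate
11 | ethyl 2,3-bis(TBS-oxy)drima-2,6,8-trien-11-oate | CC(C)(C)[Si](C)(C)OC1=C(O[Si](C)(C)C(C)(C)C)C[C@@]2(C)C(C(=O)OCC)=C(C)C=C[C@@H]2C1(C)C | intermediate
12 | ethyl 2,3-bis(TBS-oxy)drima-2,7-dien-11-oate (9-ester cis to 10-methyl; H-5 trans) | CC(C)(C)[Si](C)(C)OC1=C(O[Si](C)(C)C(C)(C)C)C[C@@]2(C)[C@H](C(=O)OCC)C(C)=CC[C@@H]2C1(C)C | intermediate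
13 | 2,3-bis(TBS-oxy)drima-2,7-dien-11-ol | CC(C)(C)[Si](C)(C)OC1=C(O[Si](C)(C)C(C)(C)C)C[C@@]2(C)[C@H](CO)C(C)=CC[C@@H]2C1(C)C | intermediate
14 | umbelliferone (7-hydroxycoumarin) | Oc1ccc2ccc(=O)oc2c1 | starting material
15 | 7-{[2,3-bis(TBS-oxy)drima-2,7-dien-11-yl]oxy}coumarin | CC(C)(C)[Si](C)(C)OC1=C(O[Si](C)(C)C(C)(C)C)C[C@@]2(C)[C@H](COc3ccc4ccc(=O)oc4c3)C(C)=CC[C@@H]2C1(C)C | intermediate
16 | 7-{[3-(TBS-oxy)-2-oxodrim-7-en-11-yl]oxy}coumarin (O-3 cis to 10-methyl) | CC(C)(C)[Si](C)(C)O[C@@H]1C(=O)C[C@@]2(C)[C@H](COc3ccc4ccc(=O)oc4c3)C(C)=CC[C@@H]2C1(C)C | intermediate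
17 | 7-{[(3S,5S,9R,10R)-3-hydroxy-2-oxodrim-7-en-11-yl]oxy}coumarin | O[C@@H]1C(=O)C[C@@]2(C)[C@H](COc3ccc4ccc(=O)oc4c3)C(C)=CC[C@@H]2C1(C)C | intermediate
18 | angelic acid, (Z)-2-methylbut-2-enoic acid | C/C=C(/C)C(=O)O | starting material
19 | angelic 2,4,6-trichlorobenzoic anhydride | C/C=C(/C)C(=O)OC(=O)c1c(Cl)cc(Cl)cc1Cl | intermediate
20 | 7-{[(3S,5S,9R,10R)-3-angeloyloxy-2-oxodrim-7-en-11-yl]oxy}coumarin | C/C=C(/C)C(=O)O[C@@H]1C(=O)C[C@@]2(C)[C@H](COc3ccc4ccc(=O)oc4c3)C(C)=CC[C@@H]2C1(C)C | target

Total steps: 12. Longest linear sequence: 11 steps (steps 2 to 12, or step 1 and steps 3 to 12).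

**Steps most likely to fail**

Step 3. After the first C–C bond the hindered gem-dimethyl terminus may fail to close onto C5, the Lewis acid may strip the silyl groups from the diene, or facial control by the C8 methyl may be incomplete, which would show up as loss of enantiomeric purity once C8 is erased. Fallback: setting out from 2 and 6, the two bonds are made one after the other. A Mukaiyama–Michael addition with silyl transfer (catalytic TBSOTf, CH2Cl2, −78 °C) should stop at the open-chain adduct, in which only C1–C10 has formed: ethyl 4-(TBS-oxy)-2,6-dimethyl-2-[3-(TBS-oxy)-4-methyl-2-oxopent-3-enyl]cyclohex-3-ene-1-carboxylate F1. After isolation, the ring B silyl enol ether is closed onto the silyloxy enone by an intramolecular Mukaiyama–Michael reaction with silyl transfer to O2 (TBSNTf2 generated from HNTf2, CH2Cl2, −40 °C to rt, or high pressure). This returns to 7.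

Step 11. Fluoride may attack the silicon on O3, or the silyl group may migrate within the enediolate, so that the transposed ketol forms; protonation may also be less face-selective than planned. Fallback: setting out from 15, both silyl groups are removed (HF·pyridine, THF) to give 17 together with the transposed ketol, 7-{[2-hydroxy-3-oxodrim-7-en-11-yl]oxy}coumarin F2. Hypervalent-iodine oxidation (DMP) of the mixture converges on the single 1,2-dione, which exists as the diosphenol, 7-{[2-hydroxy-3-oxodrima-1,7-dien-11-yl]oxy}coumarin F3, because only C1 can enolise. Silylation (TBSCl, imidazole) gives the 2-silyloxy enone F4. Luche reduction (NaBH4, CeCl3, MeOH, −78 °C) of the C3 carbonyl from the face opposite to the angular methyl gives the allylic alcohol F5. Hydrolysis of its silyl enol ether (aq. HF, MeCN) returns to 17 with unambiguous regiochemistry.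

Step 10. Substitution at the β-branched, neopentyl-like C11 may be slow, so that elimination or alkylation of the hydrazide by-product takes over. Fallback: setting out from 13, the ether is made from the other side by palladium-catalysed C–O coupling of the alcohol with commercial 7-bromocoumarin (O=c1ccc2ccc(Br)cc2o1), using Pd2(dba)3, t-BuBrettPhos, Cs2CO3, toluene, 90 °C. This forms the aryl–oxygen bond instead of the C11–oxygen bond and returns directly to 15.

**Further compounds**
F1 | step 3 | ethyl 4-(TBS-oxy)-2,6-dimethyl-2-[3-(TBS-oxy)-4-methyl-2-oxopent-3-enyl]cyclohex-3-ene-1-carboxylate | CCOC(=O)[C@H]1[C@H](C)CC(O[Si](C)(C)C(C)(C)C)=C[C@@]1(C)CC(=O)C(O[Si](C)(C)C(C)(C)C)=C(C)C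
F2 | step 11 | 7-{[2-hydroxy-3-oxodrim-7-en-11-yl]oxy}coumarin (C2 unassigned) | O=C1C(O)C[C@@]2(C)[C@H](COc3ccc4ccc(=O)oc4c3)C(C)=CC[C@@H]2C1(C)C
F3 | step 11 | 7-{[2-hydroxy-3-oxodrima-1,7-dien-11-yl]oxy}coumarin | O=C1C(O)=C[C@@]2(C)[C@H](COc3ccc4ccc(=O)oc4c3)C(C)=CC[C@@H]2C1(C)C
F4 | step 11 | 7-{[2-(TBS-oxy)-3-oxodrima-1,7-dien-11-yl]oxy}coumarin | O=C1C(O[Si](C)(C)C(C)(C)C)=C[C@@]2(C)[C@H](COc3ccc4ccc(=O)oc4c3)C(C)=CC[C@@H]2C1(C)C
F5 | step 11 | 7-{[3-hydroxy-2-(TBS-oxy)drima-1,7-dien-11-yl]oxy}coumarin (3-OH cis to 10-methyl) | O[C@@H]1C(O[Si](C)(C)C(C)(C)C)=C[C@@]2(C)[C@H](COc3ccc4ccc(=O)oc4c3)C(C)=CC[C@@H]2C1(C)C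
F0 | step 10 | none | none
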